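The hexamer is cut at the two diaryl ethers on C-2 of rings B and D, giving three dimers, and each dimer is cut inside its tetraoxygenated ring (A, C or E). Ring E has oxygen at C-1, C-3, C-4 and C-5 and hydrogen at C-2 and C-6. A thermal benzannulation of racemic 3-ethoxy-4-(3,4,5-trimethoxyphenoxy)cyclobutenone with triisopropylsiloxyacetylene builds this ring in one operation around its most hindered ether (C-4 to ring F) and leaves all four oxygens different. The precursor already carries the ring F ether, made by simple phenol alkylation. An ortho-iodo analogue gives the AB and CD dimers, which are joined by copper-mediated ether couplings and dealkylated.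

Key step: step 4

Assumption: the siloxyalkyne is not relied on as a catalogue item and is made in step 1; 3-phenylisoxazole, ethoxyacetylene (hexane solution) and TIPSOTf are taken as bought.
Remark: the target is achiral; the only stereocentres on the route are racemic sp3 carbons of the cyclobutenones and of cascade intermediates, all erased on aromatisation.
Remark: methyl and ethyl ethers are the only permanent protecting groups, and an aryl iodide (more reactive than a bromide at a doubly ortho-oxygenated carbon) is built into the second benzannulation substrate so that the AB and CD dimers arrive ready for coupling.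

Step 1
Reactants: 1 3-phenylisoxazole
Product: 4 (ethynyloxy)triisopropylsilane, via 5-lithio-3-phenylisoxazole 2 (not isolated), via lithium ethynolate 3 (not isolated)
Conditions: LiN(iPr)2 (1.0 equiv), THF, −78 to −50 °C; then TIPSOTf, −78 °C to rt
Reagents that add atoms: triisopropylsilyl trifluoromethanesulfonate, CC(C)[Si](C(C)C)(C(C)C)OS(=O)(=O)C(F)(F)F
Why: Deprotonation at C-5 of a 3-arylisoxazole sets off the known anionic ring fragmentation (N–O and C-3–C-4 cleavage) to benzonitrile and lithium ethynolate, and the bulky, hard silyl triflate should then silylate the ynolate on oxygen (ynolate O-silylation) to give the distillable silyl ynol ether.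

Step 2
Reactants: 5 3,4,5-trimethoxyphenol; 6 bromoacetic acid
Product: 7 2-(3,4,5-trimethoxyphenoxy)acetic acid
Conditions: NaOH (aq, 3 equiv), 80 °C, N2; then HCl (aq)
Reagents that add atoms: none
Why: Williamson O-alkylation of the sodium phenoxide by sodium bromoacetate is the classical entry to aryloxyacetic acids, and acidification frees the acid.

Step 3
Reactants: 7 2-(3,4,5-trimethoxyphenoxy)acetic acid; 8 ethoxyacetylene
Product: 11 racemic 3-ethoxy-4-(3,4,5-trimethoxyphenoxy)cyclobut-2-en-1-one, via acid chloride 9 (not isolated), via aryloxyketene 10 (not isolated)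
Conditions: (COCl)2, cat. DMF, CH2Cl2, 0 °C to rt, evaporate; then 8 (3 equiv), Et3N (1.5 equiv, slow addition), CH2Cl2, 0 °C to rt
Reagents that add atoms: none
Why: Dehydrochlorination of the aryloxyacetyl chloride gives the aryloxyketene (as in Staudinger ketene chemistry), which the excess ynol ether should trap in a regioselective ketene–alkyne [2+2] cycloaddition (nucleophilic CH terminus to the ketene carbonyl carbon), putting ethoxy at C-3 and aryloxy at C-4; the new C-4 centre forms racemic and is erased in step 4.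

Step 4
Reactants: 11 racemic 3-ethoxy-4-(3,4,5-trimethoxyphenoxy)cyclobut-2-en-1-one; 4 (ethynyloxy)triisopropylsilane
Product: 16 3-ethoxy-2-(3,4,5-trimethoxyphenoxy)-5-[(triisopropylsilyl)oxy]phenol, via vinylketene 12 (not isolated), via 4-vinylcyclobutenone 13 (not isolated), via dienylketene 14 (not isolated), via cyclohexadienone 15 (not isolated)
Conditions: 4 (1.5 equiv), toluene, 80 °C, Ar
Reagents that add atoms: none
Why: Thermal four-electron electrocyclic opening of 11 (aryloxy turning outward) should give vinylketene 12, whose ketene C=C adds siloxyalkyne 4 in a [2+2] cycloaddition to give 4-vinylcyclobutenone 13; this opens to dienylketene 14, which closes to 15 and tautomerises to phenol 16. The closest known reaction type is the Danheiser benzannulation of cyclobutenones with siloxy- or alkoxyalkynes to resorcinol mono-ethers. Ring E is closed by a thermally allowed disrotatory 6π electrocyclisation of 14 that makes the C-3–C-4 bond, the C-3–C-2 and C-1–C-6 bonds having been made in the [2+2]. No stereocentre remains, because C-4 of 11 and the sp3 carbons of 13 and 15 are racemic, transient and lost on aromatisation. The step needs regioselectivity only (silyloxy para to aryloxy), and the polarisation of the ynol ether secures it, since its nucleophilic CH carbon bonds to the electrophilic ketene carbonyl carbon. Excess 4 and the absence of acid or base should keep the new phenol from acylation by ketene and keep the four ring E oxygens (OH, OEt, OAr, OSi) distinct.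

Step 5
Reactants: 16 3-ethoxy-2-(3,4,5-trimethoxyphenoxy)-5-[(triisopropylsilyl)oxy]phenol
Product: 17 triisopropyl[3-ethoxy-5-methoxy-4-(3,4,5-trimethoxyphenoxy)phenoxy]silane
Conditions: Me2SO4, K2CO3, acetone, 50 °C
Reagents that add atoms: dimethyl sulfate, COS(=O)(=O)OC
Why: Williamson O-methylation of the one free phenol with a hard electrophile that favours O- over C-alkylation on this electron-rich ring, under conditions the bulky aryl silyl ether should survive.

Step 6
Reactants: 17 triisopropyl[3-ethoxy-5-methoxy-4-(3,4,5-trimethoxyphenoxy)phenoxy]silane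
Product: 18 3-ethoxy-5-methoxy-4-(3,4,5-trimethoxyphenoxy)phenol
Conditions: TBAF, AcOH, THF, 0 °C
Reagents that add atoms: none
Why: Fluoride-induced cleavage of the aryl silyl ether (Si–F bond formation), buffered with acetic acid so that the electron-rich phenoxide is protonated at once.

Step 7
Reactants: 5 3,4,5-trimethoxyphenol
Product: 19 2-iodo-3,4,5-trimethoxyphenol
Conditions: NIS (1.0 equiv), CH2Cl2, −20 to 0 °C, dark
Reagents that add atoms: N-iodosuccinimide, O=C1CCC(=O)N1I
Why: Electrophilic aromatic iodination at one of the two equivalent free positions ortho to the hydroxyl, so a single mono-iodide is expected and the stoichiometry limits di-iodination.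

Step 8
Reactants: 19 2-iodo-3,4,5-trimethoxyphenol; 6 bromoacetic acid
Product: 20 2-(2-iodo-3,4,5-trimethoxyphenoxy)acetic acid
Conditions: NaOH (aq, 3 equiv), 80 °C, N2; then HCl (aq)
Reagents that add atoms: none
Why: The same Williamson O-alkylation as in step 2, to which the aryl iodide is inert.

Step 9
Reactants: 20 2-(2-iodo-3,4,5-trimethoxyphenoxy)acetic acid; 8 ethoxyacetylene
Product: 23 racemic 3-ethoxy-4-(2-iodo-3,4,5-trimethoxyphenoxy)cyclobut-2-en-1-one, via acid chloride 21 (not isolated), via aryloxyketene 22 (not isolated)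
Conditions: (COCl)2, cat. DMF, CH2Cl2, 0 °C to rt, evaporate; then 8 (3 equiv), Et3N (1.5 equiv, slow addition), CH2Cl2, 0 °C to rt
Reagents that add atoms: none
Why: The same ketene generation and regioselective ketene–ynol ether [2+2] cycloaddition as in step 3, the ortho-iodine being a spectator and the C-4 centre again racemic and transient.

Step 10
Reactants: 23 racemic 3-ethoxy-4-(2-iodo-3,4,5-trimethoxyphenoxy)cyclobut-2-en-1-one; 4 (ethynyloxy)triisopropylsilane
Product: 28 3-ethoxy-2-(2-iodo-3,4,5-trimethoxyphenoxy)-5-[(triisopropylsilyl)oxy]phenol, via vinylketene 24 (not isolated), via 4-vinylcyclobutenone 25 (not isolated), via dienylketene 26 (not isolated), via cyclohexadienone 27 (not isolated)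
Conditions: 4 (1.5 equiv), toluene, 80 °C, Ar
Reagents that add atoms: none
Why: The Danheiser benzannulation cascade of step 4 (ring opening, [2+2], ring opening, 6π closure, tautomerisation) run on the iodo analogue, whose aryl iodide is inert to reagent-free heating, to give the dimer that serves as both the CD and the AB unit.

Step 11
Reactants: 28 3-ethoxy-2-(2-iodo-3,4,5-trimethoxyphenoxy)-5-[(triisopropylsilyl)oxy]phenol
Product: 29 triisopropyl[3-ethoxy-4-(2-iodo-3,4,5-trimethoxyphenoxy)-5-methoxyphenoxy]silane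
Conditions: Me2SO4, K2CO3, acetone, 50 °C
Reagents that add atoms: dimethyl sulfate, COS(=O)(=O)OC
Why: Williamson O-methylation of the free phenol as in step 5, leaving the silyl ether as the temporary mask of the ring C coupling oxygen.

Step 12
Reactants: 29 triisopropyl[3-ethoxy-4-(2-iodo-3,4,5-trimethoxyphenoxy)-5-methoxyphenoxy]silane
Product: 31 1-ethoxy-2-(2-iodo-3,4,5-trimethoxyphenoxy)-3,5-dimethoxybenzene, via iodo dimer phenol 30 (not isolated)
Conditions: TBAF (1.1 equiv), THF, 0 °C; then Me2SO4 (3 equiv), rt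
Reagents that add atoms: dimethyl sulfate, COS(=O)(=O)OC
Why: Fluoride cleaves the aryl silyl ether and the tetrabutylammonium phenoxide so formed should be O-methylated in the same flask (one-pot desilylation and Williamson alkylation), giving the fully alkylated AB iodide.

Step 13
Reactants: 18 3-ethoxy-5-methoxy-4-(3,4,5-trimethoxyphenoxy)phenol; 29 triisopropyl[3-ethoxy-4-(2-iodo-3,4,5-trimethoxyphenoxy)-5-methoxyphenoxy]silane
Product: 32 tetramer CDEF silyl ether
Conditions: CuI (0.3 equiv), N,N-dimethylglycine hydrochloride, Cs2CO3, 1,4-dioxane, 100 °C, Ar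
Reagents that add atoms: none
Why: Ullmann-type copper-catalysed O-arylation in which the unhindered caesium phenoxide of 18 replaces iodide at C-2 of ring D, with an amino acid ligand and an aprotic, fluoride-free medium that the bulky silyl ether should tolerate.

Step 14
Reactants: 32 tetramer CDEF silyl ether
Product: 33 tetramer CDEF phenol
Conditions: TBAF, AcOH, THF, 0 °C to rt
Reagents that add atoms: none
Why: Buffered fluoride cleavage of the aryl silyl ether frees the ring C C-1 phenol while all alkyl and diaryl ethers stay untouched.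

Step 15
Reactants: 33 tetramer CDEF phenol; 31 1-ethoxy-2-(2-iodo-3,4,5-trimethoxyphenoxy)-3,5-dimethoxybenzene
Product: 34 hexamer hexadeca-O-alkyl ether
Conditions: CuI (0.5 equiv), picolinic acid, K3PO4, DMSO, 100 °C, Ar; 31 in 1.5-fold excess
Reagents that add atoms: none
Why: Ullmann-type O-arylation of the unhindered ring C phenoxide by the ring B iodide, run with the picolinic acid system suited to ortho-substituted partners, which can be used here because no silyl ether is left.

Step 16
Reactants: 34 hexamer hexadeca-O-alkyl ether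
Product: 35 CNP0218077.0
Conditions: BBr3 (about 50 equiv), CH2Cl2, −78 °C to rt; then H2O, 0 °C, work-up under Ar
Reagents that add atoms: none
Why: Lewis acid-mediated ether cleavage in which bromide removes each methyl or ethyl group by SN2 from the boron-complexed ether, the diaryl ether C–O bonds having no sp3 carbon to attack, and hydrolysis of the aryl borates should free the sixteen hydroxyls.

Compound list
1 | 3-phenylisoxazole | c1ccc(-c2ccon2)cc1 | starting material
2 | 5-lithio-3-phenylisoxazole | [Li]c1cc(-c2ccccc2)no1 | intermediate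
3 | lithium ethynolate | [Li+].[O-]C#C | intermediate
4 | (ethynyloxy)triisopropylsilane | C#CO[Si](C(C)C)(C(C)C)C(C)C | intermediate
5 | 3,4,5-trimethoxyphenol | COc1cc(O)cc(OC)c1OC | starting material
6 | bromoacetic acid | OC(=O)CBr | starting material
7 | 2-(3,4,5-trimethoxyphenoxy)acetic acid | COc1cc(OCC(=O)O)cc(OC)c1OC | intermediate
8 | ethoxyacetylene | CCOC#C | starting material
9 | 2-(3,4,5-trimethoxyphenoxy)acetyl chloride | COc1cc(OCC(=O)Cl)cc(OC)c1OC | intermediate
10 | (3,4,5-trimethoxyphenoxy)ketene | COc1cc(OC=C=O)cc(OC)c1OC | intermediate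
11 | racemic 3-ethoxy-4-(3,4,5-trimethoxyphenoxy)cyclobut-2-en-1-one | CCOC1=CC(=O)C1Oc1cc(OC)c(OC)c(OC)c1 | intermediate
12 | (3Z)-3-ethoxy-4-(3,4,5-trimethoxyphenoxy)buta-1,3-dien-1-one (vinylketene, aryloxy trans to the ketene chain) | O=C=C/C(OCC)=C/Oc1cc(OC)c(OC)c(OC)c1 | intermediate
13 | racemic 4-[(Z)-1-ethoxy-2-(3,4,5-trimethoxyphenoxy)ethenyl]-3-[(triisopropylsilyl)oxy]cyclobut-2-en-1-one | O=C1C=C(O[Si](C(C)C)(C(C)C)C(C)C)C1/C(OCC)=C/Oc1cc(OC)c(OC)c(OC)c1 | intermediate
14 | (3E,5Z)-5-ethoxy-6-(3,4,5-trimethoxyphenoxy)-3-[(triisopropylsilyl)oxy]hexa-1,3,5-trien-1-one (dienylketene) | O=C=C/C(O[Si](C(C)C)(C(C)C)C(C)C)=C\C(OCC)=C\Oc1cc(OC)c(OC)c(OC)c1 | intermediate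
15 | racemic 5-ethoxy-6-(3,4,5-trimethoxyphenoxy)-3-[(triisopropylsilyl)oxy]cyclohexa-2,4-dien-1-one | O=C1C=C(O[Si](C(C)C)(C(C)C)C(C)C)C=C(OCC)C1Oc1cc(OC)c(OC)c(OC)c1 | intermediate
16 | 3-ethoxy-2-(3,4,5-trimethoxyphenoxy)-5-[(triisopropylsilyl)oxy]phenol (EF dimer) | CCOc1cc(O[Si](C(C)C)(C(C)C)C(C)C)cc(O)c1Oc1cc(OC)c(OC)c(OC)c1 | intermediate
17 | triisopropyl[3-ethoxy-5-methoxy-4-(3,4,5-trimethoxyphenoxy)phenoxy]silane | CCOc1cc(O[Si](C(C)C)(C(C)C)C(C)C)cc(OC)c1Oc1cc(OC)c(OC)c(OC)c1 | intermediate
18 | 3-ethoxy-5-methoxy-4-(3,4,5-trimethoxyphenoxy)phenol (EF phenol) | CCOc1cc(O)cc(OC)c1Oc1cc(OC)c(OC)c(OC)c1 | intermediate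
19 | 2-iodo-3,4,5-trimethoxyphenol | COc1cc(O)c(I)c(OC)c1OC | intermediate
20 | 2-(2-iodo-3,4,5-trimethoxyphenoxy)acetic acid | COc1cc(OCC(=O)O)c(I)c(OC)c1OC | intermediate
21 | 2-(2-iodo-3,4,5-trimethoxyphenoxy)acetyl chloride | COc1cc(OCC(=O)Cl)c(I)c(OC)c1OC | intermediate
22 | (2-iodo-3,4,5-trimethoxyphenoxy)ketene | COc1cc(OC=C=O)c(I)c(OC)c1OC | intermediate
23 | racemic 3-ethoxy-4-(2-iodo-3,4,5-trimethoxyphenoxy)cyclobut-2-en-1-one | CCOC1=CC(=O)C1Oc1cc(OC)c(OC)c(OC)c1I | intermediate
24 | (3Z)-3-ethoxy-4-(2-iodo-3,4,5-trimethoxyphenoxy)buta-1,3-dien-1-one (vinylketene) | O=C=C/C(OCC)=C/Oc1cc(OC)c(OC)c(OC)c1I | intermediate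
25 | racemic 4-[(Z)-1-ethoxy-2-(2-iodo-3,4,5-trimethoxyphenoxy)ethenyl]-3-[(triisopropylsilyl)oxy]cyclobut-2-en-1-one | O=C1C=C(O[Si](C(C)C)(C(C)C)C(C)C)C1/C(OCC)=C/Oc1cc(OC)c(OC)c(OC)c1I | intermediate
26 | (3E,5Z)-5-ethoxy-6-(2-iodo-3,4,5-trimethoxyphenoxy)-3-[(triisopropylsilyl)oxy]hexa-1,3,5-trien-1-one (dienylketene) | O=C=C/C(O[Si](C(C)C)(C(C)C)C(C)C)=C\C(OCC)=C\Oc1cc(OC)c(OC)c(OC)c1I | intermediate
27 | racemic 5-ethoxy-6-(2-iodo-3,4,5-trimethoxyphenoxy)-3-[(triisopropylsilyl)oxy]cyclohexa-2,4-dien-1-one | O=C1C=C(O[Si](C(C)C)(C(C)C)C(C)C)C=C(OCC)C1Oc1cc(OC)c(OC)c(OC)c1I | intermediate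
28 | 3-ethoxy-2-(2-iodo-3,4,5-trimethoxyphenoxy)-5-[(triisopropylsilyl)oxy]phenol | CCOc1cc(O[Si](C(C)C)(C(C)C)C(C)C)cc(O)c1Oc1cc(OC)c(OC)c(OC)c1I | intermediate
29 | triisopropyl[3-ethoxy-4-(2-iodo-3,4,5-trimethoxyphenoxy)-5-methoxyphenoxy]silane (CD iodide) | CCOc1cc(O[Si](C(C)C)(C(C)C)C(C)C)cc(OC)c1Oc1cc(OC)c(OC)c(OC)c1I | intermediate
30 | 3-ethoxy-4-(2-iodo-3,4,5-trimethoxyphenoxy)-5-methoxyphenol | CCOc1cc(O)cc(OC)c1Oc1cc(OC)c(OC)c(OC)c1I | intermediate
31 | 1-ethoxy-2-(2-iodo-3,4,5-trimethoxyphenoxy)-3,5-dimethoxybenzene (AB iodide) | CCOc1cc(OC)cc(OC)c1Oc1cc(OC)c(OC)c(OC)c1I | intermediate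
32 | triisopropyl(3-ethoxy-5-methoxy-4-{3,4,5-trimethoxy-2-[3-ethoxy-5-methoxy-4-(3,4,5-trimethoxyphenoxy)phenoxy]phenoxy}phenoxy)silane (tetramer CDEF silyl ether) | CCOc1cc(O[Si](C(C)C)(C(C)C)C(C)C)cc(OC)c1Oc1cc(OC)c(OC)c(OC)c1Oc1cc(OC)c(Oc2cc(OC)c(OC)c(OC)c2)c(OCC)c1 | intermediate
33 | 3-ethoxy-5-methoxy-4-{3,4,5-trimethoxy-2-[3-ethoxy-5-methoxy-4-(3,4,5-trimethoxyphenoxy)phenoxy]phenoxy}phenol (tetramer CDEF phenol) | CCOc1cc(O)cc(OC)c1Oc1cc(OC)c(OC)c(OC)c1Oc1cc(OC)c(Oc2cc(OC)c(OC)c(OC)c2)c(OCC)c1 | intermediate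
34 | hexadeca-O-alkyl ether of the target (thirteen methyl and three ethyl groups; one ethyl on a flanking oxygen of each of rings A, C and E) | CCOc1cc(OC)cc(OC)c1Oc1cc(OC)c(OC)c(OC)c1Oc1cc(OC)c(Oc2cc(OC)c(OC)c(OC)c2Oc2cc(OC)c(Oc3cc(OC)c(OC)c(OC)c3)c(OCC)c2)c(OCC)c1 | intermediate
35 | CNP0218077.0 (rings A to F joined by five ether oxygens: A flanked carbon to B C-1, B C-2 to C C-1, C C-4 to D C-1, D C-2 to E C-1, E C-4 to F C-1; sixteen free hydroxyls; no stereocentre) | Oc1cc(O)c(Oc2cc(O)c(O)c(O)c2Oc2cc(O)c(Oc3cc(O)c(O)c(O)c3Oc3cc(O)c(Oc4cc(O)c(O)c(O)c4)c(O)c3)c(O)c2)c(O)c1 | target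

Total step count: 16.
Longest linear sequence: 9 steps (steps 7, 8, 9, 10, 11, 13, 14, 15 and 16, from 5 to 35).

Steps most likely to fail

Step 13. The risk is that under hot carbonate the silyl group of 29 is cleaved or handed over to the phenoxide of 18. The iodide-bearing dimer then becomes a bifunctional monomer and self-condenses, and slow copper insertion at the doubly ortho-oxygenated C–I bond gives this side process time. The fallback replaces the fluoride-labile mask by a benzyl ether and sets out from 29 and 18. Compound 29 is desilylated (TBAF, AcOH, THF) to phenol 30, isolated this time, and benzylated (BnBr, K2CO3, DMF, rt) to 5-(benzyloxy)-1-ethoxy-2-(2-iodo-3,4,5-trimethoxyphenoxy)-3-methoxybenzene F1. F1 and 18 are coupled under the forcing conditions of step 15 (CuI, picolinic acid, K3PO4, DMSO, 110 °C), which a benzyl ether tolerates, to give 5-(benzyloxy)-1-ethoxy-3-methoxy-2-{3,4,5-trimethoxy-2-[3-ethoxy-5-methoxy-4-(3,4,5-trimethoxyphenoxy)phenoxy]phenoxy}benzene F2. Hydrogenolysis (H2, Pd/C, EtOAc/MeOH, rt) then frees the ring C phenol, and the fallback rejoins the route at 33, replacing steps 13 and 14.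

Step 15. The risk is that copper inserts too slowly into the C–I bond of 31, which lies between a methoxy and a bulky aryloxy group. Hydrodeiodination of 31 and oxidative decay of the electron-rich phenoxide of 33 could then overtake ether formation. The fallback reverses the polarity of the union and sets out from 31 and 33. Compound 31 is turned into the hindered phenol 6-(2-ethoxy-4,6-dimethoxyphenoxy)-2,3,4-trimethoxyphenol F3 by palladium-catalysed hydroxylation of the aryl halide (Pd2(dba)3, tBuXPhos, KOH, dioxane/H2O, 100 °C). Compound 33 is converted (Tf2O, pyridine, CH2Cl2, 0 °C) into 3-ethoxy-5-methoxy-4-{3,4,5-trimethoxy-2-[3-ethoxy-5-methoxy-4-(3,4,5-trimethoxyphenoxy)phenoxy]phenoxy}phenyl trifluoromethanesulfonate F4. Palladium-catalysed diaryl ether formation between F3 and F4 (Pd(OAc)2, tBuXPhos, K3PO4, toluene, 100 °C) should then give 34. In this pairing the congested ring is the nucleophile, which favours C–O reductive elimination, and the metal inserts at an unhindered carbon.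

Step 16. The risk is incomplete cleavage of some of the sixteen alkyl ethers (the three ethyl ethers react last), together with oxidative loss of the pyrogallol-type rings B, D and F during aqueous isolation and chromatography of the free polyphenol. The fallback captures, purifies and releases the product, and sets out from 34. After the BBr3 treatment and quench, the crude product is not purified but acetylated at once (Ac2O, pyridine, cat. DMAP, rt) to the hexadeca-O-acetate of the target F5. F5 is stable in air and is purified on silica, where under-dealkylated material separates and can be resubmitted. Acid-catalysed methanolysis (HCl from AcCl in MeOH, rt, Ar) followed by evaporation should then give 35.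

Further compounds
F1 | step 13 | 5-(benzyloxy)-1-ethoxy-2-(2-iodo-3,4,5-trimethoxyphenoxy)-3-methoxybenzene | CCOc1cc(OCc2ccccc2)cc(OC)c1Oc1cc(OC)c(OC)c(OC)c1I
F2 | step 13 | 5-(benzyloxy)-1-ethoxy-3-methoxy-2-{3,4,5-trimethoxy-2-[3-ethoxy-5-methoxy-4-(3,4,5-trimethoxyphenoxy)phenoxy]phenoxy}benzene | CCOc1cc(OCc2ccccc2)cc(OC)c1Oc1cc(OC)c(OC)c(OC)c1Oc1cc(OC)c(Oc2cc(OC)c(OC)c(OC)c2)c(OCC)c1
F3 | step 15 | 6-(2-ethoxy-4,6-dimethoxyphenoxy)-2,3,4-trimethoxyphenol | CCOc1cc(OC)cc(OC)c1Oc1cc(OC)c(OC)c(OC)c1O
F4 | step 15 | 3-ethoxy-5-methoxy-4-{3,4,5-trimethoxy-2-[3-ethoxy-5-methoxy-4-(3,4,5-trimethoxyphenoxy)phenoxy]phenoxy}phenyl trifluoromethanesulfonate | CCOc1cc(OS(=O)(=O)C(F)(F)F)cc(OC)c1Oc1cc(OC)c(OC)c(OC)c1Oc1cc(OC)c(Oc2cc(OC)c(OC)c(OC)c2)c(OCC)c1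
F5 | step 16 | hexadeca-O-acetate of the target | CC(=O)Oc1cc(OC(C)=O)cc(OC(C)=O)c1Oc1cc(OC(C)=O)c(OC(C)=O)c(OC(C)=O)c1Oc1cc(OC(C)=O)c(Oc2cc(OC(C)=O)c(OC(C)=O)c(OC(C)=O)c2Oc2cc(OC(C)=O)c(Oc3cc(OC(C)=O)c(OC(C)=O)c(OC(C)=O)c3)c(OC(C)=O)c2)c(OC(C)=O)c1
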